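**Strategy.** The depside ester is not made by acylating ring B with an aromatic acid; instead ring A is grown on the ring B oxygen. Ring A, whose C1 carries the ester carbonyl, C2 and C4 oxygen and C6 a methyl group, is an acetate-derived tetraketide, so its C1–C6 bond is disconnected to the ring B aryl ester of 3,5,7-trioxooctanoic acid. One amine-mediated aldol/dehydration closes ring A and aromatizes it with the hindered ester already in place. The precursor is obtained by capturing a diketo acylketene with a ring B phenol whose acid and ortho-hydroxyl are masked as allyl ester and allyl ether; C3 hydroxymethyl and the methyl ethers follow.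

Key step: step 8

Remark on the chemistry: the target is achiral; triketo ester 10 exists as a keto–enol mixture, is written in the all-keto form and is carried forward without chromatography.

**Step 1**
Reactants: 1 2,2,6-trimethyl-4H-1,3-dioxin-4-one
Product: 2 2,2-dimethyl-6-(2-oxopropyl)-4H-1,3-dioxin-4-one
Conditions: LiN(SiMe3)2 (1.0 equiv), THF, −78 °C; acetyl chloride (0.5 equiv), −78 °C; aq. NH4Cl
Reagents that add atoms: acetyl chloride CC(=O)Cl
Why: Vinylogous Claisen-type C-acylation at the methyl carbon of the lithium dienolate, run with the dienolate in excess so that the more acidic product is deprotonated and is not acylated a second time.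

**Step 2**
Reactants: 2 2,2-dimethyl-6-(2-oxopropyl)-4H-1,3-dioxin-4-one
Product: 3 6-(2,4-dioxopentyl)-2,2-dimethyl-4H-1,3-dioxin-4-one
Conditions: LiN(iPr)2 (2.3 equiv), THF, −78 °C; N-methoxy-N-methylacetamide, −78 → −30 °C; 1 M HCl
Reagents that add atoms: N-methoxy-N-methylacetamide CC(=O)N(C)OC
Why: Crossed Claisen condensation of the dianion, whose terminal methyl carbanion is the most nucleophilic site, with a Weinreb amide whose chelated tetrahedral adduct prevents over-addition until the acidic quench.

**Step 3**
Reactants: 4 methyl 2,4-dihydroxy-3,6-dimethylbenzoate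
Product: 5 methyl 2-hydroxy-4-(methoxymethoxy)-3,6-dimethylbenzoate
Conditions: MOMCl (1.1 equiv), K2CO3, acetone, 0 °C → rt
Reagents that add atoms: chloromethyl methyl ether COCCl
Why: Williamson-type O-alkylation should take only the more acidic, non-chelated 4-OH, because the 2-OH is hydrogen-bonded to the ester carbonyl and flanked by two substituents.

**Step 4**
Reactants: 5 methyl 2-hydroxy-4-(methoxymethoxy)-3,6-dimethylbenzoate
Product: 6 2-hydroxy-4-(methoxymethoxy)-3,6-dimethylbenzoic acid
Conditions: KOH, DMSO/H2O, 90 °C; then cold 1 M HCl to pH 3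
Reagents that add atoms: potassium hydroxide [K+].[OH-]
Why: Saponification of the di-ortho-substituted ester is forced by hot KOH in aqueous DMSO, the acetal is inert to base, and cold acidification avoids decarboxylation and acetal loss.

**Step 5**
Reactants: 6 2-hydroxy-4-(methoxymethoxy)-3,6-dimethylbenzoic acid
Product: 7 allyl 2-(allyloxy)-4-(methoxymethoxy)-3,6-dimethylbenzoate
Conditions: allyl bromide (3 equiv), K2CO3, DMF, 60 °C
Reagents that add atoms: allyl bromide C=CCBr
Why: Carboxylate alkylation and Williamson etherification of the remaining chelated phenol should occur in one operation with excess allylic halide in a dipolar aprotic solvent.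

**Step 6**
Reactants: 7 allyl 2-(allyloxy)-4-(methoxymethoxy)-3,6-dimethylbenzoate
Product: 8 allyl 2-(allyloxy)-4-hydroxy-3,6-dimethylbenzoate
Conditions: HCl (cat.), MeOH/THF, 45 °C
Reagents that add atoms: none
Why: Acid-catalysed acetal exchange with methanol removes the methoxymethyl group as dimethoxymethane, while the di-ortho-substituted allyl ester and the allyl ether are inert to dilute acid.

**Step 7**
Reactants: 3 6-(2,4-dioxopentyl)-2,2-dimethyl-4H-1,3-dioxin-4-one; 8 allyl 2-(allyloxy)-4-hydroxy-3,6-dimethylbenzoate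
Product: 10 allyl 2-(allyloxy)-3,6-dimethyl-4-[(3,5,7-trioxooctanoyl)oxy]benzoate, via acylketene 9 (not isolated)
Conditions: 8 (1.5 equiv), toluene, 110 °C, short heating with acetone swept out by N2; evaporate, use crude
Reagents that add atoms: none
Why: Thermal retro-hetero-Diels–Alder loss of acetone gives an acylketene that the phenol, used in excess and recoverable after step 8, should capture by O–H addition (acylketene trapping), since ring B offers no other nucleophilic site.

**Step 8**
Reactants: 10 allyl 2-(allyloxy)-3,6-dimethyl-4-[(3,5,7-trioxooctanoyl)oxy]benzoate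
Product: 12 allyl 2-(allyloxy)-4-[(2,4-dihydroxy-6-methylbenzoyl)oxy]-3,6-dimethylbenzoate, via cyclic aldol adduct 11 (not isolated)
Conditions: Et3N (3 equiv), CH2Cl2, −20 °C → rt; then 1 M HCl wash
Reagents that add atoms: none
Why: Triethylamine generates the enolate at chain C2, the carbon flanked by the aryl ester and the C3 ketone, and this carbon adds to the C7 ketone in a 6-(enolexo)-exo-trig aldol closure that forms the ring A C1–C6 bond and gives β-hydroxy ketone 11. E1cB loss of water followed by enolization of the former C3 and C5 ketones aromatizes the ring irreversibly to the 2,4-dihydroxy-6-methylbenzoate. The closest known reaction type is the biomimetic aldol aromatization of alkyl 3,5,7-triketo esters to resorcylates, the laboratory counterpart of orsellinate biosynthesis. The two stereocentres of 11 are formed without control and are erased on aromatization, so the product is achiral. The selectivity required is carbon attack from C2 on C7 in preference to attack of the C5 enol oxygen (pyrone) or of C6 (Claisen mode) on the ester carbonyl, both of which would expel ring B phenoxide. It should be secured by a non-nucleophilic amine in an aprotic solvent at low temperature, by the absence of chelating metal ions that favour the Claisen mode, and by C7 being the only ketone not tied up in the enolized 3,5-dicarbonyl unit.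

**Step 9**
Reactants: 12 allyl 2-(allyloxy)-4-[(2,4-dihydroxy-6-methylbenzoyl)oxy]-3,6-dimethylbenzoate
Product: 14 allyl 2-(allyloxy)-4-[(3-formyl-2,4-dihydroxy-6-methylbenzoyl)oxy]-3,6-dimethylbenzoate, via chloro(methoxy)methyl arene 13 (not isolated)
Conditions: TiCl4 (3 equiv), Cl2CHOMe (1.2 equiv), CH2Cl2, −78 → 0 °C; ice/1 M HCl
Reagents that add atoms: dichloromethyl methyl ether COC(Cl)Cl; water O
Why: Rieche formylation in which the titanium phenoxides of ring A should direct the chloro(methoxy)methyl cation to C3, the position ortho to both oxygens, while ring B has no free phenol and is deactivated, and hydrolysis of 13 on work-up releases the aldehyde.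

**Step 10**
Reactants: 14 allyl 2-(allyloxy)-4-[(3-formyl-2,4-dihydroxy-6-methylbenzoyl)oxy]-3,6-dimethylbenzoate
Product: 15 allyl 2-(allyloxy)-4-[(3-formyl-2,4-dimethoxy-6-methylbenzoyl)oxy]-3,6-dimethylbenzoate
Conditions: MeI (6 equiv), K2CO3, DMF, rt → 40 °C
Reagents that add atoms: iodomethane CI
Why: Williamson methylation of both chelated phenols is driven by excess iodomethane in DMF, and the di-ortho-substituted depside ester should resist the phenoxide and carbonate present.

**Step 11**
Reactants: 15 allyl 2-(allyloxy)-4-[(3-formyl-2,4-dimethoxy-6-methylbenzoyl)oxy]-3,6-dimethylbenzoate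
Product: 16 allyl 2-(allyloxy)-4-{[3-(hydroxymethyl)-2,4-dimethoxy-6-methylbenzoyl]oxy}-3,6-dimethylbenzoate
Conditions: NaBH4, THF/MeOH, 0 °C; aq. NH4Cl
Reagents that add atoms: none
Why: Chemoselective borohydride reduction of the aldehyde, which is far more electrophilic than the hindered aryl and allyl esters, and the new alkoxide sits meta to the ester so that no lactone can form.

**Step 12**
Reactants: 16 allyl 2-(allyloxy)-4-{[3-(hydroxymethyl)-2,4-dimethoxy-6-methylbenzoyl]oxy}-3,6-dimethylbenzoate
Product: 17 2-hydroxy-4-{[3-(hydroxymethyl)-2,4-dimethoxy-6-methylbenzoyl]oxy}-3,6-dimethylbenzoic acid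
Conditions: Pd(PPh3)4 (5 mol%), morpholine (10 equiv), THF, rt; cold aqueous citric acid (pH 4) work-up
Reagents that add atoms: none
Why: Tsuji–Trost deallylation in which zerovalent palladium ionizes the allyl ester and the allyl aryl ether to π-allyl complexes that morpholine intercepts, under near-neutral conditions that should leave the depside ester and the electron-rich benzylic alcohol untouched.

**Compound list**
1 | 2,2,6-trimethyl-4H-1,3-dioxin-4-one | CC1=CC(=O)OC(C)(C)O1 | starting material
2 | 2,2-dimethyl-6-(2-oxopropyl)-4H-1,3-dioxin-4-one | CC(=O)CC1=CC(=O)OC(C)(C)O1 | intermediate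
3 | 6-(2,4-dioxopentyl)-2,2-dimethyl-4H-1,3-dioxin-4-one | CC(=O)CC(=O)CC1=CC(=O)OC(C)(C)O1 | intermediate
4 | methyl 2,4-dihydroxy-3,6-dimethylbenzoate | COC(=O)c1c(C)cc(O)c(C)c1O | starting material
5 | methyl 2-hydroxy-4-(methoxymethoxy)-3,6-dimethylbenzoate | COCOc1cc(C)c(C(=O)OC)c(O)c1C | intermediate
6 | 2-hydroxy-4-(methoxymethoxy)-3,6-dimethylbenzoic acid | COCOc1cc(C)c(C(=O)O)c(O)c1C | intermediate
7 | allyl 2-(allyloxy)-4-(methoxymethoxy)-3,6-dimethylbenzoate | COCOc1cc(C)c(C(=O)OCC=C)c(OCC=C)c1C | intermediate
8 | allyl 2-(allyloxy)-4-hydroxy-3,6-dimethylbenzoate | Oc1cc(C)c(C(=O)OCC=C)c(OCC=C)c1C | intermediate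
9 | 3,5,7-trioxooct-1-en-1-one (acylketene, not isolated) | CC(=O)CC(=O)CC(=O)C=C=O | intermediate
10 | allyl 2-(allyloxy)-3,6-dimethyl-4-[(3,5,7-trioxooctanoyl)oxy]benzoate (keto–enol mixture, drawn all-keto) | CC(=O)CC(=O)CC(=O)CC(=O)Oc1cc(C)c(C(=O)OCC=C)c(OCC=C)c1C | intermediate
11 | allyl 2-(allyloxy)-4-[(2-hydroxy-2-methyl-4,6-dioxocyclohexane-1-carbonyl)oxy]-3,6-dimethylbenzoate (not isolated; racemic mixture of diastereomers) | CC1(O)CC(=O)CC(=O)C1C(=O)Oc1cc(C)c(C(=O)OCC=C)c(OCC=C)c1C | intermediate
12 | allyl 2-(allyloxy)-4-[(2,4-dihydroxy-6-methylbenzoyl)oxy]-3,6-dimethylbenzoate | Cc1cc(O)cc(O)c1C(=O)Oc1cc(C)c(C(=O)OCC=C)c(OCC=C)c1C | intermediate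
13 | allyl 2-(allyloxy)-4-{[3-(chloro(methoxy)methyl)-2,4-dihydroxy-6-methylbenzoyl]oxy}-3,6-dimethylbenzoate (not isolated; racemic) | COC(Cl)c1c(O)cc(C)c(C(=O)Oc2cc(C)c(C(=O)OCC=C)c(OCC=C)c2C)c1O | intermediate
14 | allyl 2-(allyloxy)-4-[(3-formyl-2,4-dihydroxy-6-methylbenzoyl)oxy]-3,6-dimethylbenzoate | Cc1cc(O)c(C=O)c(O)c1C(=O)Oc1cc(C)c(C(=O)OCC=C)c(OCC=C)c1C | intermediate
15 | allyl 2-(allyloxy)-4-[(3-formyl-2,4-dimethoxy-6-methylbenzoyl)oxy]-3,6-dimethylbenzoate | COc1cc(C)c(C(=O)Oc2cc(C)c(C(=O)OCC=C)c(OCC=C)c2C)c(OC)c1C=O | intermediate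
16 | allyl 2-(allyloxy)-4-{[3-(hydroxymethyl)-2,4-dimethoxy-6-methylbenzoyl]oxy}-3,6-dimethylbenzoate | COc1cc(C)c(C(=O)Oc2cc(C)c(C(=O)OCC=C)c(OCC=C)c2C)c(OC)c1CO | intermediate
17 | 2-hydroxy-4-{[3-(hydroxymethyl)-2,4-dimethoxy-6-methylbenzoyl]oxy}-3,6-dimethylbenzoic acid | COc1cc(C)c(C(=O)Oc2cc(C)c(C(=O)O)c(O)c2C)c(OC)c1CO | target

**Step count.** Total: 12 steps. Longest linear sequence: 10 steps (4 → 17 through steps 3 to 12); the dioxinone arm (steps 1 and 2) joins at step 7.

**Steps most likely to fail**

Step 8 (key step). The enolized chain may close through oxygen (lactonization to a 4-hydroxy-2-pyrone) or through C6 onto the ester carbonyl (Claisen mode), in both cases expelling ring B phenoxide, or the reaction may stall at the aldol adduct. The fallback brings ring A in already aromatic and sets out from 8. Commercial 2,4-dihydroxy-6-methylbenzoic acid would be acetylated (Ac2O, pyridine) to 2,4-diacetoxy-6-methylbenzoic acid F1. Mixed-anhydride esterification of F1 with 8 ((CF3CO)2O, toluene, rt) should give allyl 2-(allyloxy)-4-[(2,4-diacetoxy-6-methylbenzoyl)oxy]-3,6-dimethylbenzoate F2. Hydrazinolysis of the two unhindered aryl acetates (N2H4·H2O, THF/MeOH, 0 °C) then comes back to the route at 12.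

Step 7. Self-capture of the acylketene by its own C5 enol oxygen may outrun addition of the hindered phenol, and aryl ester 10 may revert to ketene on prolonged heating. The fallback captures the ketene with a primary alcohol and makes the depside bond afterwards by classical esterification; it sets out from 3. Thermolysis of 3 with benzyl alcohol (toluene, 110 °C) should give benzyl 3,5,7-trioxooctanoate F3, which Et3N in CH2Cl2 aromatizes to benzyl 2,4-dihydroxy-6-methylbenzoate F4. Rieche formylation (TiCl4, Cl2CHOMe, CH2Cl2) would give benzyl 3-formyl-2,4-dihydroxy-6-methylbenzoate F5, any C5 isomer being separable at this simple stage. Methylation (MeI, K2CO3, DMF) gives benzyl 3-formyl-2,4-dimethoxy-6-methylbenzoate F6, and hydrogenolysis (H2, Pd/C, EtOAc) gives 3-formyl-2,4-dimethoxy-6-methylbenzoic acid F7. Esterification of F7 with 8 ((CF3CO)2O, toluene, rt) comes back to the route at 15.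

Step 9. Substitution may occur at ring A C5 in competition with C3, and the Lewis acid may cleave the ring B allyl ether that sits ortho to the ester. The fallback changes the order of methylation and formylation, so that the carbon is delivered from a single phenoxide with one free ortho position and without a strong Lewis acid; it sets out from 12. Mono-methylation of the non-chelated 4-OH (MeI 1.05 equiv, K2CO3, acetone, rt) should give allyl 2-(allyloxy)-4-[(2-hydroxy-4-methoxy-6-methylbenzoyl)oxy]-3,6-dimethylbenzoate F8. Magnesium-phenoxide-directed ortho-formylation (MgCl2, Et3N, paraformaldehyde, MeCN, reflux) can then reach only C3, giving allyl 2-(allyloxy)-4-[(3-formyl-2-hydroxy-4-methoxy-6-methylbenzoyl)oxy]-3,6-dimethylbenzoate F9. Methylation of the remaining phenol (MeI, K2CO3, DMF) comes back to the route at 15.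

**Further compounds**
F1 | step 8 | 2,4-diacetoxy-6-methylbenzoic acid | CC(=O)Oc1cc(C)c(C(=O)O)c(OC(C)=O)c1
F2 | step 8 | allyl 2-(allyloxy)-4-[(2,4-diacetoxy-6-methylbenzoyl)oxy]-3,6-dimethylbenzoate | CC(=O)Oc1cc(C)c(C(=O)Oc2cc(C)c(C(=O)OCC=C)c(OCC=C)c2C)c(OC(C)=O)c1
F3 | step 7 | benzyl 3,5,7-trioxooctanoate | CC(=O)CC(=O)CC(=O)CC(=O)OCc1ccccc1
F4 | step 7 | benzyl 2,4-dihydroxy-6-methylbenzoate | Cc1cc(O)cc(O)c1C(=O)OCc1ccccc1
F5 | step 7 | benzyl 3-formyl-2,4-dihydroxy-6-methylbenzoate | Cc1cc(O)c(C=O)c(O)c1C(=O)OCc1ccccc1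
F6 | step 7 | benzyl 3-formyl-2,4-dimethoxy-6-methylbenzoate | COc1cc(C)c(C(=O)OCc2ccccc2)c(OC)c1C=O
F7 | step 7 | 3-formyl-2,4-dimethoxy-6-methylbenzoic acid | COc1cc(C)c(C(=O)O)c(OC)c1C=O
F8 | step 9 | allyl 2-(allyloxy)-4-[(2-hydroxy-4-methoxy-6-methylbenzoyl)oxy]-3,6-dimethylbenzoate | COc1cc(C)c(C(=O)Oc2cc(C)c(C(=O)OCC=C)c(OCC=C)c2C)c(O)c1
F9 | step 9 | allyl 2-(allyloxy)-4-[(3-formyl-2-hydroxy-4-methoxy-6-methylbenzoyl)oxy]-3,6-dimethylbenzoate | COc1cc(C)c(C(=O)Oc2cc(C)c(C(=O)OCC=C)c(OCC=C)c2C)c(O)c1C=O
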